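**Retrosynthetic overview**
1. All atoms come from two bought arenes. Ketone 1 carries ring A and C7–C9 (C7 = future carbinol carbon, C8 = ether carbon, C9 = methyl) and is brominated at C8 to racemic 2. Phenol 3 carries ring B and its allyl group.
2. Key disconnection, the C8–O(aryl) ether bond: 2 and 3 are joined by an enantioconvergent copper-catalysed O-alkylation through the planar radical 4. This gives (S)-ketone 5 and sets C8.
3. Last disconnection, the C7–H bond of the carbinol: chelation-controlled hydride addition to 5 sets C7 from C8 and gives the (7R,8S)-erythro target 6, which is (1R,2S) in chain numbering.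
4. No ring is formed at any stage, since both benzene rings are bought intact, and no protecting group is used.

Assumption: the sense of induction of the new step 2 cannot be known in advance; the two antipodes of Ph-BOX are equally available, and the route is written for the one that gives (S)-5.

**Step 1**
Reactants: 1 3',4'-dimethoxypropiophenone [1-(3,4-dimethoxyphenyl)propan-1-one]
Product: 2 rac-2-bromo-1-(3,4-dimethoxyphenyl)propan-1-one
Conditions: CuBr2 (2.1 equiv), EtOAc/CHCl3 1:1, reflux, 3 h
Reagents that add atoms: CuBr2, Br[Cu]Br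
Why: King–Ostrum alpha-bromination, in which CuBr2 brominates the enol of the aryl ketone only at the alpha-carbon and leaves the acyl-deactivated dimethoxyarene alone; the new centre is deliberately racemic because step 2 erases it.

**Step 2**
Reactants: 2 rac-2-bromo-1-(3,4-dimethoxyphenyl)propan-1-one (1.2 equiv); 3 4-allyl-2,6-dimethoxyphenol (methoxyeugenol, 1.0 equiv)
Product: 5 (2S)-2-(4-allyl-2,6-dimethoxyphenoxy)-1-(3,4-dimethoxyphenyl)propan-1-one, via alpha-keto radical 4 (not isolated)
Conditions: Cu(MeCN)4PF6 (10 mol %), Ph-BOX (12 mol %, enantiomer as required for (S)-5), Cs2CO3 (1.2 equiv, powdered), 4 Å MS, toluene (0.05 M), −20 °C, Ar, dark, 48 h; cold filtration through neutral silica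
Reagents that add atoms: none
Why: Proposed new method: the neutral (BOX)Cu–OAr complex of monovalent copper, formed from 3 and Cs2CO3, abstracts bromine from either enantiomer of 2 to give the planar radical 4 and (BOX)Cu(OAr)Br of divalent copper; 4 is trapped at the metal, with its carbonyl oxygen as a second contact point, to give a trivalent copper alkyl aryloxide, and C–O reductive elimination inside the C2-symmetric ligand pocket releases (S)-5 and monovalent copper, so both enantiomers of 2 converge on one enantiomer of 5 and C8 is set by the ligand; the insoluble base, the non-polar solvent and −20 °C hold back the racemic SN2 path, E2 loss of HBr and enolisation of 5; the closest known reaction types are the copper-catalysed enantioconvergent substitution of racemic alpha-halo amides by oxygen nucleophiles, the nickel-catalysed enantioconvergent cross-coupling of racemic alpha-bromo ketones, and the Cu/BOX Kharasch–Sosnovsky radical C–O coupling, whereas an alpha-bromo aryl ketone combined with a 2,6-disubstituted phenol has not been shown.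

**Step 3**
Reactants: 5 (2S)-2-(4-allyl-2,6-dimethoxyphenoxy)-1-(3,4-dimethoxyphenyl)propan-1-one
Product: 6 (1R,2S)-2-(4-allyl-2,6-dimethoxyphenoxy)-1-(3,4-dimethoxyphenyl)propan-1-ol
Conditions: Zn(BH4)2 (1.0 equiv, 0.15 M stock solution in Et2O), Et2O/CH2Cl2 4:1, −78 → −40 °C, 2 h; sat. aq NH4Cl
Reagents that add atoms: none
Why: Cram-chelate (chelation-controlled) 1,2-induction, in which divalent zinc ties the carbonyl oxygen and the C8 aryloxy oxygen (helped by an ortho-methoxy group) into a five-membered chelate and hydride enters from the face bearing C8–H rather than C8–CH3, converting (8S) into (7R,8S)-erythro, while the non-basic cold medium leaves C8 and the allyl alkene untouched.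

**Compound list**
1 | 3',4'-dimethoxypropiophenone | CCC(=O)c1ccc(OC)c(OC)c1 | starting material
2 | rac-2-bromo-1-(3,4-dimethoxyphenyl)propan-1-one | CC(Br)C(=O)c1ccc(OC)c(OC)c1 | intermediate
3 | 4-allyl-2,6-dimethoxyphenol (methoxyeugenol) | C=CCc1cc(OC)c(O)c(OC)c1 | starting material
4 | 1-(3,4-dimethoxyphenyl)-1-oxopropan-2-yl radical (planar, achiral, not isolated) | C[CH]C(=O)c1ccc(OC)c(OC)c1 | intermediate
5 | (2S)-2-(4-allyl-2,6-dimethoxyphenoxy)-1-(3,4-dimethoxyphenyl)propan-1-one | C=CCc1cc(OC)c(O[C@@H](C)C(=O)c2ccc(OC)c(OC)c2)c(OC)c1 | intermediate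
6 | (1R,2S)-2-(4-allyl-2,6-dimethoxyphenoxy)-1-(3,4-dimethoxyphenyl)propan-1-ol, (7R,8S)-erythro | C=CCc1cc(OC)c(O[C@@H](C)[C@H](O)c2ccc(OC)c(OC)c2)c(OC)c1 | target

**Total step count:** 3
**Longest linear sequence:** 3 steps (1 → 2 → 5 → 6)

**Steps most likely to fail**

1) Step 2, the new step.
- Risks:
  - A racemic SN2 background reaction.
  - E2 elimination to the aryl vinyl ketone, followed by oxa-Michael addition of 3.
  - Addition of radical 4 to the allyl group.
  - Slow turnover with the hindered, easily oxidised phenol.
  - Base-induced loss of ee in 5.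
- Fallback: this uses known chemistry only, sets out from 3 and comes back at 5, and then needs neither 1 nor 2. Mitsunobu reaction of 3 with bought methyl (R)-lactate, C[C@@H](O)C(=O)OC (PPh3, DIAD, THF, 0 °C, clean SN2 inversion), gives methyl (2S)-2-(4-allyl-2,6-dimethoxyphenoxy)propanoate F1. MeNHOMe·HCl with iPrMgCl (THF, −20 °C) converts it into (2S)-2-(4-allyl-2,6-dimethoxyphenoxy)-N-methoxy-N-methylpropanamide F2. This amide takes up exactly one equivalent of 3,4-dimethoxyphenylmagnesium bromide F3, made from bought 4-bromoveratrole and Mg in THF, at 0 °C to give 5.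

2) Step 3.
- Risk: the aryl ether oxygen is a weak donor, so chelation may be incomplete and the erythro/threo ratio only modest.
- Fallback: this sets out from 5 and comes back at 6. The opposite facial bias is used on purpose and then corrected. The non-chelating bulky hydride KBH(s-Bu)3 (THF, −78 °C, Felkin–Anh control) gives (1S,2S)-2-(4-allyl-2,6-dimethoxyphenoxy)-1-(3,4-dimethoxyphenyl)propan-1-ol F4, the threo isomer. Mitsunobu inversion at C7 with 4-nitrobenzoic acid (PPh3, DIAD, toluene, 0 °C) gives (1R,2S)-2-(4-allyl-2,6-dimethoxyphenoxy)-1-(3,4-dimethoxyphenyl)propyl 4-nitrobenzoate F5. K2CO3 in MeOH then releases 6.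

3) Step 1.
- Risks: competing bromination of the electron-rich ring, or incomplete conversion.
- Fallback: this sets out from 1 and comes back at 2. The enol is made first and brominated under neutral, cold conditions. TMSOTf and Et3N (CH2Cl2, 0 °C) give (Z)-[1-(3,4-dimethoxyphenyl)prop-1-en-1-yl]oxytrimethylsilane F6, which reacts with NBS (THF, −78 °C) at the enol carbon only to give 2.

**Further compounds**
F1 | step 2 | methyl (2S)-2-(4-allyl-2,6-dimethoxyphenoxy)propanoate | C=CCc1cc(OC)c(O[C@@H](C)C(=O)OC)c(OC)c1
F2 | step 2 | (2S)-2-(4-allyl-2,6-dimethoxyphenoxy)-N-methoxy-N-methylpropanamide | C=CCc1cc(OC)c(O[C@@H](C)C(=O)N(C)OC)c(OC)c1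
F3 | step 2 | 3,4-dimethoxyphenylmagnesium bromide | COc1ccc([Mg]Br)cc1OC
F4 | step 3 | (1S,2S)-2-(4-allyl-2,6-dimethoxyphenoxy)-1-(3,4-dimethoxyphenyl)propan-1-ol | C=CCc1cc(OC)c(O[C@@H](C)[C@@H](O)c2ccc(OC)c(OC)c2)c(OC)c1
F5 | step 3 | (1R,2S)-2-(4-allyl-2,6-dimethoxyphenoxy)-1-(3,4-dimethoxyphenyl)propyl 4-nitrobenzoate | C=CCc1cc(OC)c(O[C@@H](C)[C@H](OC(=O)c3ccc(cc3)[N+](=O)[O-])c2ccc(OC)c(OC)c2)c(OC)c1
F6 | step 1 | (Z)-[1-(3,4-dimethoxyphenyl)prop-1-en-1-yl]oxytrimethylsilane | C/C=C(\O[Si](C)(C)C)c1ccc(OC)c(OC)c1
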